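**Retrosynthetic overview**

1. The strategy rests on ring A (C1 OMe, C2 H, C3 OH, C4 p-hydroxybenzyl, C5 arylethyl, C6 p-hydroxybenzyl). It is a resorcinol monomethyl ether whose C4 and C6 carry the same group, so it maps onto a 4,6-dibenzyl-5-(arylethyl)cyclohexane-1,3-dione in which methylation of either carbonyl leads to the same arene.
2. Target ⇐ tris(benzyl ether) (hydrogenolysis) ⇐ 3-methoxycyclohexenone (dehydrogenation) ⇐ symmetric dione (enol etherification) ⇐ β-keto ester (dealkoxycarbonylation).
3. β-Keto ester ⇐ Michael–Claisen product, by dianion C-benzylation at the ester-bearing carbon (ring A C6).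
4. Michael–Claisen product ⇐ α-benzyl enone + dimethyl malonate, forming C5–C6 and C1–C2. C2–C3–C4 are the CH3–CO–C(benzyl) unit of the enone, C5 is its β-carbon and C6–C1 are two malonate carbons. Ring A is the only ring built; the three phenolic rings are bought intact.
5. Enone ⇐ Horner–Wadsworth–Emmons olefination of an α-benzylated ketophosphonate with 3-[3-(benzyloxy)phenyl]propanal, which places the benzyl group on the α-carbon without ambiguity.

Key step: step 6

Assumption: the cyclohexane-1,3-diones are written as diketo tautomers although they are largely enolized. Their ring stereocentres are racemic, are drawn as the expected all-equatorial isomers, and do not affect the target because all become sp2 in step 10.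

**Route**

Step 1
Reactants: 1 3-(3-hydroxyphenyl)propanoic acid
Product: 2 benzyl 3-[3-(benzyloxy)phenyl]propanoate
Conditions: BnBr (2.2 equiv), K2CO3, DMF, 60 °C
Reagents that add atoms: benzyl bromide, BrCc1ccccc1
Why: Williamson-type O-alkylation of both the phenoxide and the carboxylate by benzyl bromide should give the benzyl ether benzyl ester in one operation.

Step 2
Reactants: 2 benzyl 3-[3-(benzyloxy)phenyl]propanoate
Product: 3 3-[3-(benzyloxy)phenyl]propan-1-ol
Conditions: LiAlH4, THF, 0 °C to rt; aqueous work-up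
Reagents that add atoms: none
Why: Hydride reduction of the ester with LiAlH4 gives the primary alcohol, and the aryl benzyl ether is inert to hydride.

Step 3
Reactants: 3 3-[3-(benzyloxy)phenyl]propan-1-ol
Product: 4 3-[3-(benzyloxy)phenyl]propanal
Conditions: TEMPO (cat.), PhI(OAc)2, CH2Cl2, rt
Reagents that add atoms: none
Why: TEMPO-catalysed oxidation with PhI(OAc)2 as terminal oxidant stops at the aldehyde for unhindered primary alcohols and leaves benzyl ethers alone.

Step 4
Reactants: 5 diethyl (2-oxopropyl)phosphonate; 6 4-(benzyloxy)benzyl chloride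
Product: 7 diethyl {1-[4-(benzyloxy)phenyl]-3-oxobutan-2-yl}phosphonate (racemic)
Conditions: NaH (1 equiv), THF, 0 °C; then 6, Bu4NI (cat.), 60 °C; slight excess of 5
Reagents that add atoms: none
Why: C-alkylation of the sodium salt of a β-ketophosphonate by a benzylic halide under iodide catalysis puts the benzyl group on the carbon between P=O and C=O, the future enone α-carbon; the racemic stereocentre disappears in step 5.

Step 5
Reactants: 7 diethyl {1-[4-(benzyloxy)phenyl]-3-oxobutan-2-yl}phosphonate; 4 3-[3-(benzyloxy)phenyl]propanal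
Product: 8 (3E)-3-[4-(benzyloxy)benzyl]-6-[3-(benzyloxy)phenyl]hex-3-en-2-one
Conditions: Ba(OH)2·8H2O (activated), THF/H2O 40:1, rt
Reagents that add atoms: none
Why: Horner–Wadsworth–Emmons olefination of an α-substituted β-ketophosphonate under mild Ba(OH)2 conditions tolerates the enolizable aldehyde and should give mainly the E trisubstituted enone; the Z isomer would serve equally in step 6.

Step 6
Reactants: 8 (3E)-3-[4-(benzyloxy)benzyl]-6-[3-(benzyloxy)phenyl]hex-3-en-2-one; 9 dimethyl malonate
Product: 11 methyl all-trans-3-[4-(benzyloxy)benzyl]-2-{2-[3-(benzyloxy)phenyl]ethyl}-4,6-dioxocyclohexane-1-carboxylate (racemic), via keto diester 10 (not isolated)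
Conditions: 9 (1.5 equiv), NaOMe (2 equiv), MeOH, reflux; then aq. HCl, 0 °C
Reagents that add atoms: none
Why: Methoxide forms the malonate anion, which adds reversibly in a Michael reaction to the β-carbon of 8 (ring A C5–C6) to give keto diester 10; the methyl-side ketone enolate of 10 then attacks one ester carbonyl and expels methoxide (ring A C1–C2), and irreversible deprotonation of the resulting β-diketone pulls both equilibria forward. The closest known reaction type is the base-mediated Michael–Claisen annulation of enones with malonic esters, as in the preparation of 5,5-dimethylcyclohexane-1,3-dione from mesityl oxide. Ring A closes in a 6-(enolendo)-exo-trig mode. The three new stereocentres (cyclohexane C1, C2, C3) are under thermodynamic control: C1 and C3 are epimerizable under methoxide and should settle trans to the C2 side chain with all three groups equatorial, and since the product is racemic and all three centres are planarized in step 10 no further control is needed. The step needs regioselectivity for benzyl at ring A C4 and arylethyl at C5, which the enone fixes by carrying benzyl on its α-carbon and arylethyl on its β-carbon; only the methyl enolate can close a six-membered ring, because the other α-carbon would have to form a four-membered ring.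

Step 7
Reactants: 11 methyl all-trans-3-[4-(benzyloxy)benzyl]-2-{2-[3-(benzyloxy)phenyl]ethyl}-4,6-dioxocyclohexane-1-carboxylate; 6 4-(benzyloxy)benzyl chloride
Product: 12 methyl 1,3-bis[4-(benzyloxy)benzyl]-2-{2-[3-(benzyloxy)phenyl]ethyl}-4,6-dioxocyclohexane-1-carboxylate (racemic; both benzyl groups trans to the arylethyl group)
Conditions: LiN(i-Pr)2 (2.3 equiv), THF–DMPU, −78 to 0 °C; then 6, Bu4NI (cat.), −78 °C to rt; aq. NH4Cl, then dilute HCl
Reagents that add atoms: none
Why: Two equivalents of amide base form the dianion (diketonate plus ester enolate at the only doubly activated C–H), and as in Hauser/Weiler dianion alkylations of β-dicarbonyl compounds the last-formed, most basic carbon should be benzylated to a quaternary centre, trans to the neighbouring arylethyl group (a configuration of no consequence).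

Step 8
Reactants: 12 methyl 1,3-bis[4-(benzyloxy)benzyl]-2-{2-[3-(benzyloxy)phenyl]ethyl}-4,6-dioxocyclohexane-1-carboxylate
Product: 13 4,6-bis[4-(benzyloxy)benzyl]-5-{2-[3-(benzyloxy)phenyl]ethyl}cyclohexane-1,3-dione (meso; benzyl groups cis to each other and trans to the arylethyl group)
Conditions: LiCl (3 equiv), DMSO, H2O, 140 °C
Reagents that add atoms: none
Why: Krapcho dealkoxycarbonylation: chloride attacks the methyl group of the hindered β-keto ester in an SN2 reaction, the β-keto carboxylate loses CO2, and the epimerizable C–H centres should settle in the all-equatorial meso dione.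

Step 9
Reactants: 13 4,6-bis[4-(benzyloxy)benzyl]-5-{2-[3-(benzyloxy)phenyl]ethyl}cyclohexane-1,3-dione
Product: 14 4,6-bis[4-(benzyloxy)benzyl]-5-{2-[3-(benzyloxy)phenyl]ethyl}-3-methoxycyclohex-2-en-1-one (racemic)
Conditions: MeOH, TsOH·H2O (cat.), 3 Å molecular sieves, reflux
Reagents that add atoms: methanol, CO
Why: Acid-catalysed enol etherification of a cyclic 1,3-dione gives O-methylation only, and because 13 is meso its two carbonyls give enantiomeric enol ethers that lead to the same arene.

Step 10
Reactants: 14 4,6-bis[4-(benzyloxy)benzyl]-5-{2-[3-(benzyloxy)phenyl]ethyl}-3-methoxycyclohex-2-en-1-one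
Product: 17 2,4-bis[4-(benzyloxy)benzyl]-3-{2-[3-(benzyloxy)phenyl]ethyl}-5-methoxyphenol, via selenide 15 (not isolated), via dienone 16 (not isolated)
Conditions: LiN(i-Pr)2 (1.1 equiv), THF, −78 °C; PhSeBr; then 30% H2O2, pyridine, CH2Cl2, 0 °C to rt
Reagents that add atoms: benzeneselenenyl bromide, Br[Se]c1ccccc1 (adds PhSe to intermediate 15 only; nothing from it remains in 17)
Why: Kinetic α′-deprotonation of the vinylogous ester, selenenylation trans to the C5 side chain to give selenide 15, then oxidation at selenium and syn-elimination of PhSeOH toward the cis C5–H give dienone 16, which tautomerizes at once to the phenol (selenoxide elimination followed by aromatization).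

Step 11
Reactants: 17 2,4-bis[4-(benzyloxy)benzyl]-3-{2-[3-(benzyloxy)phenyl]ethyl}-5-methoxyphenol
Product: 18 2,4-bis(4-hydroxybenzyl)-3-[2-(3-hydroxyphenyl)ethyl]-5-methoxyphenol (target)
Conditions: H2 (1 atm), 10% Pd/C, EtOAc/MeOH, rt
Reagents that add atoms: none
Why: Hydrogenolysis over palladium on carbon cleaves the three O-benzyl ethers and should leave the aryl methyl ether, the diarylmethane C–C bonds and the arenes untouched.

**Compound list**

1 | 3-(3-hydroxyphenyl)propanoic acid | OC(=O)CCc1cccc(O)c1 | starting material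
2 | benzyl 3-[3-(benzyloxy)phenyl]propanoate | O=C(CCc1cccc(OCc2ccccc2)c1)OCc1ccccc1 | intermediate
3 | 3-[3-(benzyloxy)phenyl]propan-1-ol | OCCCc1cccc(OCc2ccccc2)c1 | intermediate
4 | 3-[3-(benzyloxy)phenyl]propanal | O=CCCc1cccc(OCc2ccccc2)c1 | intermediate
5 | diethyl (2-oxopropyl)phosphonate | CCOP(=O)(CC(C)=O)OCC | starting material
6 | 4-(benzyloxy)benzyl chloride | ClCc1ccc(OCc2ccccc2)cc1 | starting material
7 | diethyl {1-[4-(benzyloxy)phenyl]-3-oxobutan-2-yl}phosphonate (racemic) | CCOP(=O)(OCC)C(Cc1ccc(OCc2ccccc2)cc1)C(C)=O | intermediate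
8 | (3E)-3-[4-(benzyloxy)benzyl]-6-[3-(benzyloxy)phenyl]hex-3-en-2-one | CC(=O)/C(Cc1ccc(OCc2ccccc2)cc1)=C/CCc1cccc(OCc2ccccc2)c1 | intermediate
9 | dimethyl malonate | COC(=O)CC(=O)OC | starting material
10 | dimethyl 2-{2-[4-(benzyloxy)benzyl]-1-{2-[3-(benzyloxy)phenyl]ethyl}-3-oxobutyl}malonate (racemic Michael adduct, not isolated) | COC(=O)C(C(=O)OC)[C@@H](CCc1cccc(OCc2ccccc2)c1)[C@H](Cc1ccc(OCc2ccccc2)cc1)C(C)=O | intermediate
11 | methyl all-trans-3-[4-(benzyloxy)benzyl]-2-{2-[3-(benzyloxy)phenyl]ethyl}-4,6-dioxocyclohexane-1-carboxylate (racemic) | COC(=O)[C@H]1C(=O)CC(=O)[C@@H](Cc2ccc(OCc3ccccc3)cc2)[C@@H]1CCc1cccc(OCc2ccccc2)c1 | intermediate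
12 | methyl 1,3-bis[4-(benzyloxy)benzyl]-2-{2-[3-(benzyloxy)phenyl]ethyl}-4,6-dioxocyclohexane-1-carboxylate (racemic; benzyl groups trans to the arylethyl group) | COC(=O)[C@]1(Cc2ccc(OCc3ccccc3)cc2)C(=O)CC(=O)[C@@H](Cc2ccc(OCc3ccccc3)cc2)[C@@H]1CCc1cccc(OCc2ccccc2)c1 | intermediate
13 | 4,6-bis[4-(benzyloxy)benzyl]-5-{2-[3-(benzyloxy)phenyl]ethyl}cyclohexane-1,3-dione (meso) | O=C1CC(=O)[C@@H](Cc2ccc(OCc3ccccc3)cc2)[C@H](CCc2cccc(OCc3ccccc3)c2)[C@H]1Cc1ccc(OCc2ccccc2)cc1 | intermediate
14 | 4,6-bis[4-(benzyloxy)benzyl]-5-{2-[3-(benzyloxy)phenyl]ethyl}-3-methoxycyclohex-2-en-1-one (racemic) | COC1=CC(=O)[C@@H](Cc2ccc(OCc3ccccc3)cc2)[C@H](CCc2cccc(OCc3ccccc3)c2)[C@H]1Cc1ccc(OCc2ccccc2)cc1 | intermediate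
15 | 4,6-bis[4-(benzyloxy)benzyl]-5-{2-[3-(benzyloxy)phenyl]ethyl}-3-methoxy-6-(phenylselanyl)cyclohex-2-en-1-one (racemic, not isolated) | COC1=CC(=O)[C@]([Se]c2ccccc2)(Cc2ccc(OCc3ccccc3)cc2)[C@H](CCc2cccc(OCc3ccccc3)c2)[C@H]1Cc1ccc(OCc2ccccc2)cc1 | intermediate
16 | 4,6-bis[4-(benzyloxy)benzyl]-5-{2-[3-(benzyloxy)phenyl]ethyl}-3-methoxycyclohexa-2,5-dien-1-one (racemic, not isolated) | COC1=CC(=O)C(Cc2ccc(OCc3ccccc3)cc2)=C(CCc2cccc(OCc3ccccc3)c2)[C@H]1Cc1ccc(OCc2ccccc2)cc1 | intermediate
17 | 2,4-bis[4-(benzyloxy)benzyl]-3-{2-[3-(benzyloxy)phenyl]ethyl}-5-methoxyphenol | COc1cc(O)c(Cc2ccc(OCc3ccccc3)cc2)c(CCc2cccc(OCc3ccccc3)c2)c1Cc1ccc(OCc2ccccc2)cc1 | intermediate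
18 | 2,4-bis(4-hydroxybenzyl)-3-[2-(3-hydroxyphenyl)ethyl]-5-methoxyphenol | COc1cc(O)c(Cc2ccc(O)cc2)c(CCc2cccc(O)c2)c1Cc1ccc(O)cc1 | target

**Step count**

Total: 11 steps. Longest linear sequence: 10 steps (steps 1–3 and 5–11); step 4 is a one-step side branch.

**Steps most likely to fail**

Step 7 (dianion benzylation). The second deprotonation may be incomplete, or alkylation may go to oxygen or to the carbon between the two carbonyls instead of the hindered ester-bearing carbon, where a quaternary centre must form next to a tertiary one. The fallback sets out from 11 and comes back at 13. Keto ester 11 would first be dealkoxycarbonylated (LiCl, wet DMSO, 140 °C) to trans-4-[4-(benzyloxy)benzyl]-5-{2-[3-(benzyloxy)phenyl]ethyl}cyclohexane-1,3-dione F1. Its dianion (LiN(i-Pr)2, 2.2 equiv, THF–HMPA, −78 to 0 °C) should form at the unsubstituted C6 methylene, as is known for cyclohexane-1,3-dione dianions, and alkylation with chloride 6 would give 13 directly. No quaternary carbon is built, and steps 7 and 8 are replaced.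

Step 6 (Michael–Claisen ring formation). The Michael equilibrium may lie on the side of the hindered α,β-disubstituted enone, the enone may deconjugate under base, or the dione anion of the product may add to unreacted enone. The fallback sets out from 8 and 9 and comes back at 11. Dimethyl malonate 9 would be converted (LiN(i-Pr)2, Me3SiCl, THF, −78 °C) into its silyl ketene acetal, methyl 3-methoxy-3-[(trimethylsilyl)oxy]prop-2-enoate F2. An irreversible Mukaiyama–Michael addition of F2 to enone 8 (Sc(OTf)3 cat., CH2Cl2, −78 °C to rt, acidic work-up) would give keto diester 10, now isolated. The Claisen closure of 10 to 11 would then be run on its own with NaOMe in MeOH.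

Step 10 (dehydrogenation to the arene). The electron-rich phenol may be over-oxidized by the selenium oxidants and H2O2, and the selenoxide may eliminate toward the exocyclic benzylic hydrogens, which would call for a separate base isomerization. The fallback sets out from 14 and comes back at 17. Enone 14 would be converted (LiN(i-Pr)2, Me3SiCl, THF, −78 °C) into the silyl dienol ether ({2,4-bis[4-(benzyloxy)benzyl]-3-{2-[3-(benzyloxy)phenyl]ethyl}-5-methoxycyclohexa-1,5-dien-1-yl}oxy)trimethylsilane F3. Saegusa–Ito oxidation of F3 with Pd(OAc)2 (1 equiv, MeCN, rt) proceeds through a palladium enolate and β-hydride elimination to dienone 16, which tautomerizes to 17 with no peroxide present.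

**Further compounds**

F1 | step 7 | trans-4-[4-(benzyloxy)benzyl]-5-{2-[3-(benzyloxy)phenyl]ethyl}cyclohexane-1,3-dione (racemic) | O=C1CC(=O)[C@@H](Cc2ccc(OCc3ccccc3)cc2)[C@H](CCc2cccc(OCc3ccccc3)c2)C1
F2 | step 6 | methyl (E)-3-methoxy-3-[(trimethylsilyl)oxy]prop-2-enoate (either geometry serves) | COC(=O)/C=C(\OC)O[Si](C)(C)C
F3 | step 10 | ({2,4-bis[4-(benzyloxy)benzyl]-3-{2-[3-(benzyloxy)phenyl]ethyl}-5-methoxycyclohexa-1,5-dien-1-yl}oxy)trimethylsilane (racemic) | COC1=CC(O[Si](C)(C)C)=C(Cc2ccc(OCc3ccccc3)cc2)[C@H](CCc2cccc(OCc3ccccc3)c2)[C@H]1Cc1ccc(OCc2ccccc2)cc1
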